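**Retrosynthetic overview**
- C6–O ester: Mitsunobu inversion of the C6-epimeric macrocyclic alcohol with (Z)-2-(acetoxymethyl)but-2-enoic acid (from tert-butyl but-2-ynoate by vinylalumination).
- Key C6–C7 bond: intramolecular CrCl2 Barbier closure in which C7, the β-carbon of a 3-(bromomethyl)butenolide (a homoenolate equivalent), attacks the C6 aldehyde. This closes the ten-membered ring, creates the exo-methylene and sets C6 and C7.
- Butenolide: ring-closing metathesis of the 2-(bromomethyl)acrylate of a C8 vinyl carbinol. C14–OAc and C8–OH come from i-Bu2AlH opening of an (E)-α-alkylidene-γ-lactone, whose ring fixes the ring-cis C1=C10 geometry.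
- C1=C10: Horner–Wadsworth–Emmons union of a C1 aldehyde (geraniol; Sharpless epoxidation sets C4) with a phosphono lactone from triethyl phosphonoacetate and (S)-2-vinyloxirane (sets C8).
- Ring order: five-membered lactone first (metathesis), ten-membered carbocycle last (chromium).

Assumption: locants C1–C15 follow germacrane numbering of the target (C4 carbinol, C6 acyloxy carbon, C7 ring-fusion CH, C8 lactone carbinol, C12 lactone C=O, C13 exo-methylene, C14 CH2OAc, C15 methyl); (S)-2-vinyloxirane is taken as commercially available in high ee.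

**Route**

Step 1
Reactants: 1 geraniol
Product: 2 (2S,3S)-2,3-epoxygeraniol
Conditions: Ti(OiPr)4 (5 mol%), L-(+)-diethyl tartrate (6 mol%), t-BuOOH, 4 Å molecular sieves, CH2Cl2, −20 °C
Reagents that add atoms: tert-butyl hydroperoxide, CC(C)(C)OO
Why: Katsuki–Sharpless asymmetric epoxidation is chemoselective for the allylic-alcohol alkene and, with the L-(+)-tartrate ligand, delivers oxygen to the face that gives the (2S,3S)-epoxide (about 95% ee), which fixes the future C4 carbinol centre.

Step 2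
Reactants: 2 (2S,3S)-2,3-epoxygeraniol
Product: 3 (3S)-3,7-dimethyloct-6-ene-1,3-diol
Conditions: NaAlH2(OCH2CH2OCH3)2, THF, 0 °C → rt; aq. NaOH
Reagents that add atoms: none
Why: Regioselective reductive opening of a 2,3-epoxy alcohol: hydride is delivered intramolecularly from the alkoxyaluminate to C2 (C3 is fully substituted), so the 1,3-diol forms with the C–O bond at the stereocentre untouched.

Step 3
Reactants: 3 (3S)-3,7-dimethyloct-6-ene-1,3-diol
Product: 4 (4S)-2,2,4-trimethyl-4-(4-methylpent-3-en-1-yl)-1,3-dioxane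
Conditions: Me2C(OMe)2, PPTS (cat.), CH2Cl2, rt
Reagents that add atoms: 2,2-dimethoxypropane, COC(C)(C)OC
Why: Acid-catalysed transketalisation ties the primary and the tertiary hydroxyl into a six-membered acetonide, masking both (future C6–OH and C4–OH) for the basic and hydride steps without touching the stereocentre.

Step 4
Reactants: 4 (4S)-2,2,4-trimethyl-4-(4-methylpent-3-en-1-yl)-1,3-dioxane
Product: 6 3-[(4S)-2,2,4-trimethyl-1,3-dioxan-4-yl]propanal, via ozonide 5 (not isolated)
Conditions: O3, CH2Cl2, −78 °C; then Me2S, −78 °C → rt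
Reagents that add atoms: ozone, [O-][O+]=O
Why: Ozonolysis with reductive work-up cleaves the only alkene to the C1 aldehyde and acetone, and the acetal is inert.

Step 5
Reactants: 7 triethyl phosphonoacetate; 8 (S)-2-vinyloxirane
Product: 10 diethyl [(5R)-5-ethenyl-2-oxooxolan-3-yl]phosphonate (both C3 epimers), via sodium alkoxide 9 (not isolated)
Conditions: NaH, THF, 0 → 60 °C; aq. HCl work-up
Reagents that add atoms: none
Why: Epoxide alkylation–lactonisation: under basic, Lewis-acid-free conditions the phosphonoacetate carbanion opens the vinyl epoxide by SN2 at the unsubstituted carbon, and at moderate temperature the alkoxide lactonises onto the ethyl ester (5-exo-trig) faster than it transfers the phosphoryl group, so C8 comes unchanged from the epoxide.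

Step 6
Reactants: 6 3-[(4S)-2,2,4-trimethyl-1,3-dioxan-4-yl]propanal; 10 diethyl [(5R)-5-ethenyl-2-oxooxolan-3-yl]phosphonate
Product: 11 (3E,5R)-5-ethenyl-3-{3-[(4S)-2,2,4-trimethyl-1,3-dioxan-4-yl]propylidene}oxolan-2-one
Conditions: NaH, THF, 0 °C → rt
Reagents that add atoms: none
Why: Horner–Wadsworth–Emmons olefination of the α-phosphono lactone gives mainly the (E)-alkylidene lactone, in which the new chain (C2) is cis to the ring CH2 (future C9) and trans to the carbonyl (future C14), which is the ring-cis C1=C10 geometry of the target (the minor Z isomer is removed by chromatography).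

Step 7
Reactants: 11 (3E,5R)-5-ethenyl-3-{3-[(4S)-2,2,4-trimethyl-1,3-dioxan-4-yl]propylidene}oxolan-2-one
Product: 12 (2E)-2-[(2R)-2-hydroxybut-3-en-1-yl]-5-[(4S)-2,2,4-trimethyl-1,3-dioxan-4-yl]pent-2-en-1-ol
Conditions: i-Bu2AlH (4 equiv), CH2Cl2, −78 → 0 °C; aq. KNaC4H4O6
Reagents that add atoms: none
Why: 1,2-Reduction of the conjugated lactone through the lactol gives the primary allylic alcohol (C14) and frees the C8 carbinol, with alkene geometry, C8 and the acetonide untouched.

Step 8
Reactants: 12 (2E)-2-[(2R)-2-hydroxybut-3-en-1-yl]-5-[(4S)-2,2,4-trimethyl-1,3-dioxan-4-yl]pent-2-en-1-ol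
Product: 13 (2E)-2-[(2R)-2-hydroxybut-3-en-1-yl]-5-[(4S)-2,2,4-trimethyl-1,3-dioxan-4-yl]pent-2-en-1-yl acetate
Conditions: AcCl (1.05 equiv), 2,4,6-collidine, CH2Cl2, −78 °C
Reagents that add atoms: acetyl chloride, CC(=O)Cl
Why: Kinetically controlled chemoselective acetylation with AcCl and collidine at low temperature acylates the unhindered primary allylic hydroxyl and leaves the secondary C8 hydroxyl free.

Step 9
Reactants: 13 (2E)-2-[(2R)-2-hydroxybut-3-en-1-yl]-5-[(4S)-2,2,4-trimethyl-1,3-dioxan-4-yl]pent-2-en-1-yl acetate; 14 2-(bromomethyl)acrylic acid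
Product: 15 (3R,5E)-5-(acetoxymethyl)-8-[(4S)-2,2,4-trimethyl-1,3-dioxan-4-yl]octa-1,5-dien-3-yl 2-(bromomethyl)prop-2-enoate
Conditions: dicyclohexylcarbodiimide, DMAP (5 mol%), CH2Cl2, −20 → 0 °C
Reagents that add atoms: none
Why: Steglich esterification acylates the only free hydroxyl (C8) with retention, and low temperature with only catalytic DMAP limits attack on the allylic bromide.

Step 10
Reactants: 15 (3R,5E)-5-(acetoxymethyl)-8-[(4S)-2,2,4-trimethyl-1,3-dioxan-4-yl]octa-1,5-dien-3-yl 2-(bromomethyl)prop-2-enoate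
Product: 16 (2E)-2-{[(2R)-4-(bromomethyl)-5-oxo-2,5-dihydrofuran-2-yl]methyl}-5-[(4S)-2,2,4-trimethyl-1,3-dioxan-4-yl]pent-2-en-1-yl acetate
Conditions: second-generation Hoveyda–Grubbs catalyst RuCl2(H2IMes)(=CH-C6H4-2-OiPr) (10 mol%), toluene (5 mM), 80 °C, Ar sparge
Reagents that add atoms: none
Why: Ring-closing metathesis between the vinyl group and the acrylate alkene forms the five-membered butenolide with loss of ethene; the phosphine-free catalyst tolerates the allylic bromide and the hindered trisubstituted C1=C10 alkene does not compete.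

Step 11
Reactants: 16 (2E)-2-{[(2R)-4-(bromomethyl)-5-oxo-2,5-dihydrofuran-2-yl]methyl}-5-[(4S)-2,2,4-trimethyl-1,3-dioxan-4-yl]pent-2-en-1-yl acetate
Product: 17 (2E,6S)-2-{[(2R)-4-(bromomethyl)-5-oxo-2,5-dihydrofuran-2-yl]methyl}-6,8-dihydroxy-6-methyloct-2-en-1-yl acetate
Conditions: AcOH/THF/H2O (3:1:1), rt
Reagents that add atoms: none
Why: Acetal hydrolysis: the strained 4,4-disubstituted acetonide cleaves under mild aqueous acetic acid that leaves the allylic bromide, the acetate and the lactone intact.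

Step 12
Reactants: 17 (2E,6S)-2-{[(2R)-4-(bromomethyl)-5-oxo-2,5-dihydrofuran-2-yl]methyl}-6,8-dihydroxy-6-methyloct-2-en-1-yl acetate
Product: 18 (2E,6S)-2-{[(2R)-4-(bromomethyl)-5-oxo-2,5-dihydrofuran-2-yl]methyl}-6-hydroxy-6-methyl-8-oxooct-2-en-1-yl acetate
Conditions: TEMPO (10 mol%), PhI(OAc)2, CH2Cl2, rt
Reagents that add atoms: none
Why: Oxoammonium (TEMPO) oxidation touches only the primary alcohol, the tertiary alcohol cannot be oxidised, and the near-neutral conditions spare the β-hydroxy aldehyde, which is used at once.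

Step 13
Reactants: 18 (2E,6S)-2-{[(2R)-4-(bromomethyl)-5-oxo-2,5-dihydrofuran-2-yl]methyl}-6-hydroxy-6-methyl-8-oxooct-2-en-1-yl acetate
Product: 21 [(3aR,4S,6S,9E,11aR)-4,6-dihydroxy-6-methyl-3-methylidene-2-oxo-2,3,3a,4,5,6,7,8,11,11a-decahydrocyclodeca[b]furan-10-yl]methyl acetate (C6 epimer of the natural alcohol), via allylchromium 19 (not isolated), via chromium alkoxide 20 (not isolated)
Conditions: CrCl2 (8 equiv), THF (1 mM), rt, syringe-pump addition of 18; aq. NH4Cl
Reagents that add atoms: none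
Why: Proposed new method: ring-forming version of the known chromium-mediated 2-(alkoxycarbonyl)allylation of aldehydes by 3-(bromomethyl)butenolides (Nozaki–Hiyama–Kishi/Barbier type), in which two CrCl2 reduce the C13–Br bond to an allylchromium (trivalent chromium) whose nucleophilic carbon is C7, the normally electrophilic β-carbon of the lactone, and this adds SE2′ to the C6 aldehyde under high dilution to close the ten-membered ring and regenerate the exo-methylene; C7 is set by attack on the butenolide face opposite the C8 substituent (trans-fused lactone), and C6 by the chair Zimmerman–Traxler transition state of the ring-locked E-type allylchromium with the aldehyde chain pseudo-equatorial (anti adduct, 6S), the sense also seen in related macrocyclic Barbier closures of germacranolides.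

Step 14
Reactants: 22 tert-butyl but-2-ynoate
Product: 25 tert-butyl (2Z)-2-(acetoxymethyl)but-2-enoate, via vinylalane 23 (not isolated), via aluminium alkoxide 24 (not isolated)
Conditions: i-Bu2AlH, N-methylmorpholine N-oxide, THF, 0 °C; (CH2O)n, rt; then Ac2O, pyridine, DMAP, 0 °C
Reagents that add atoms: formaldehyde (from paraformaldehyde), C=O; acetic anhydride, CC(=O)OC(C)=O
Why: Vinylalumination–aldol: syn-hydroalumination of the ynoate puts aluminium at C2 cis to the new C3–H, the α-alumino enoate adds to formaldehyde with the methyl group ending cis to the ester (Z), and the aluminium alkoxide is acetylated in the same flask.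

Step 15
Reactants: 25 tert-butyl (2Z)-2-(acetoxymethyl)but-2-enoate
Product: 26 (2Z)-2-(acetoxymethyl)but-2-enoic acid
Conditions: CF3CO2H/CH2Cl2 (1:4), 0 °C → rt
Reagents that add atoms: none
Why: Acidolysis of the tert-butyl ester (loss of isobutene) frees the acid without touching the acetate or the Z-alkene.

Step 16
Reactants: 21 [(3aR,4S,6S,9E,11aR)-4,6-dihydroxy-6-methyl-3-methylidene-2-oxo-2,3,3a,4,5,6,7,8,11,11a-decahydrocyclodeca[b]furan-10-yl]methyl acetate; 26 (2Z)-2-(acetoxymethyl)but-2-enoic acid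
Product: 28 CNP0280960.1, via alkoxyphosphonium salt 27 (not isolated)
Conditions: PPh3, DIAD (betaine preformed), toluene, 0 °C → rt
Reagents that add atoms: none
Why: Mitsunobu esterification: the preformed PPh3–DIAD betaine turns the C6 hydroxyl into an alkoxyphosphonium ion that the carboxylate of 26 displaces by SN2 with inversion, converting 6S into the required 6R acyloxy centre, while the tertiary hydroxyl is inert and no free phosphine is left to add to the enoates.

**Compound list**

1 | geraniol, (2E)-3,7-dimethylocta-2,6-dien-1-ol | CC(C)=CCC/C(C)=C/CO | starting material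
2 | (2S,3S)-2,3-epoxygeraniol, [(2S,3S)-3-methyl-3-(4-methylpent-3-en-1-yl)oxiran-2-yl]methanol | CC(C)=CCC[C@]1(C)O[C@H]1CO | intermediate
3 | (3S)-3,7-dimethyloct-6-ene-1,3-diol | CC(C)=CCC[C@](C)(O)CCO | intermediate
4 | (4S)-2,2,4-trimethyl-4-(4-methylpent-3-en-1-yl)-1,3-dioxane | CC(C)=CCC[C@]1(C)OC(C)(C)OCC1 | intermediate
5 | ozonide of 4 (not isolated): 3,3-dimethyl-5-{2-[(4S)-2,2,4-trimethyl-1,3-dioxan-4-yl]ethyl}-1,2,4-trioxolane | CC1(C)OOC(CC[C@]2(C)OC(C)(C)OCC2)O1 | intermediate
6 | 3-[(4S)-2,2,4-trimethyl-1,3-dioxan-4-yl]propanal | O=CCC[C@]1(C)OC(C)(C)OCC1 | intermediate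
7 | triethyl phosphonoacetate | CCOC(=O)CP(=O)(OCC)OCC | starting material
8 | (S)-2-vinyloxirane, (2S)-2-ethenyloxirane | C=C[C@H]1CO1 | starting material
9 | sodium alkoxide of ethyl (4R)-2-(diethoxyphosphoryl)-4-hydroxyhex-5-enoate (not isolated) | CCOC(=O)C(C[C@@H]([O-])C=C)P(=O)(OCC)OCC.[Na+] | intermediate
10 | diethyl [(5R)-5-ethenyl-2-oxooxolan-3-yl]phosphonate (both C3 epimers) | O=C1O[C@@H](C=C)CC1P(=O)(OCC)OCC | intermediate
11 | (3E,5R)-5-ethenyl-3-{3-[(4S)-2,2,4-trimethyl-1,3-dioxan-4-yl]propylidene}oxolan-2-one | O=C1O[C@@H](C=C)C/C1=C\CC[C@]2(C)OC(C)(C)OCC2 | intermediate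
12 | (2E)-2-[(2R)-2-hydroxybut-3-en-1-yl]-5-[(4S)-2,2,4-trimethyl-1,3-dioxan-4-yl]pent-2-en-1-ol | OC/C(C[C@@H](O)C=C)=C/CC[C@]1(C)OC(C)(C)OCC1 | intermediate
13 | (2E)-2-[(2R)-2-hydroxybut-3-en-1-yl]-5-[(4S)-2,2,4-trimethyl-1,3-dioxan-4-yl]pent-2-en-1-yl acetate | CC(=O)OC/C(C[C@@H](O)C=C)=C/CC[C@]1(C)OC(C)(C)OCC1 | intermediate
14 | 2-(bromomethyl)acrylic acid, 2-(bromomethyl)prop-2-enoic acid | C=C(CBr)C(=O)O | starting material
15 | (3R,5E)-5-(acetoxymethyl)-8-[(4S)-2,2,4-trimethyl-1,3-dioxan-4-yl]octa-1,5-dien-3-yl 2-(bromomethyl)prop-2-enoate | CC(=O)OC/C(C[C@@H](OC(=O)C(=C)CBr)C=C)=C/CC[C@]1(C)OC(C)(C)OCC1 | intermediate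
16 | (2E)-2-{[(2R)-4-(bromomethyl)-5-oxo-2,5-dihydrofuran-2-yl]methyl}-5-[(4S)-2,2,4-trimethyl-1,3-dioxan-4-yl]pent-2-en-1-yl acetate | CC(=O)OC/C(C[C@H]1OC(=O)C(CBr)=C1)=C/CC[C@]2(C)OC(C)(C)OCC2 | intermediate
17 | (2E,6S)-2-{[(2R)-4-(bromomethyl)-5-oxo-2,5-dihydrofuran-2-yl]methyl}-6,8-dihydroxy-6-methyloct-2-en-1-yl acetate | CC(=O)OC/C(C[C@H]1OC(=O)C(CBr)=C1)=C/CC[C@](C)(O)CCO | intermediate
18 | (2E,6S)-2-{[(2R)-4-(bromomethyl)-5-oxo-2,5-dihydrofuran-2-yl]methyl}-6-hydroxy-6-methyl-8-oxooct-2-en-1-yl acetate | CC(=O)OC/C(C[C@H]1OC(=O)C(CBr)=C1)=C/CC[C@](C)(O)CC=O | intermediate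
19 | allylchromium from 18 (not isolated): dichloro{[(5R)-5-[(2E,6S)-2-(acetoxymethyl)-6-hydroxy-6-methyl-8-oxooct-2-en-1-yl]-2-oxo-2,5-dihydrofuran-3-yl]methyl}chromium, trivalent chromium | CC(=O)OC/C(C[C@H]1OC(=O)C(C[Cr](Cl)Cl)=C1)=C/CC[C@](C)(O)CC=O | intermediate
20 | chromium alkoxide (not isolated): alcohol 21 carrying CrCl2 on the new C6 oxygen, trivalent chromium | C=C1C(=O)O[C@@H]2C/C(COC(C)=O)=C\CC[C@](C)(O)C[C@H](O[Cr](Cl)Cl)[C@@H]12 | intermediate
21 | [(3aR,4S,6S,9E,11aR)-4,6-dihydroxy-6-methyl-3-methylidene-2-oxo-2,3,3a,4,5,6,7,8,11,11a-decahydrocyclodeca[b]furan-10-yl]methyl acetate; trans-fused lactone, C6–OH epimeric to the target's C6–O (the 3a descriptor reads R here and S in 28 only because the CIP ranking at that carbon changes on acylation) | C=C1C(=O)O[C@@H]2C/C(COC(C)=O)=C\CC[C@](C)(O)C[C@H](O)[C@@H]12 | intermediate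
22 | tert-butyl but-2-ynoate | CC#CC(=O)OC(C)(C)C | starting material
23 | vinylalane (not isolated): tert-butyl 2-(diisobutylalumanyl)but-2-enoate with Al cis to the C3 hydrogen | C/C=C(/[Al](CC(C)C)CC(C)C)C(=O)OC(C)(C)C | intermediate
24 | aluminium alkoxide (not isolated): tert-butyl (2Z)-2-{[(diisobutylalumanyl)oxy]methyl}but-2-enoate | C/C=C(/CO[Al](CC(C)C)CC(C)C)C(=O)OC(C)(C)C | intermediate
25 | tert-butyl (2Z)-2-(acetoxymethyl)but-2-enoate | C/C=C(/COC(C)=O)C(=O)OC(C)(C)C | intermediate
26 | (2Z)-2-(acetoxymethyl)but-2-enoic acid | C/C=C(/COC(C)=O)C(=O)O | intermediate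
27 | alkoxyphosphonium salt (not isolated): 21 carrying Ph3P+ on the C6 oxygen, counter-ion the carboxylate of 26 | C=C1C(=O)O[C@@H]2C/C(COC(C)=O)=C\CC[C@](C)(O)C[C@H](O[P+](c3ccccc3)(c3ccccc3)c3ccccc3)[C@@H]12.C/C=C(/COC(C)=O)C(=O)[O-] | intermediate
28 | CNP0280960.1, (3aS,4R,6S,9E,11aR)-10-(acetoxymethyl)-6-hydroxy-6-methyl-3-methylidene-2-oxo-2,3,3a,4,5,6,7,8,11,11a-decahydrocyclodeca[b]furan-4-yl (2Z)-2-(acetoxymethyl)but-2-enoate | C=C1C(=O)O[C@@H]2C/C(COC(C)=O)=C\CC[C@](C)(O)C[C@@H](OC(=O)/C(=C\C)COC(C)=O)[C@@H]12 | target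

**Step count and risks**

Total: 16 steps. Longest linear sequence: 13 steps (1 to 28 through steps 1–4, 6–13 and 16); step 5 and steps 14–15 are side branches.

The three steps most likely to fail are step 13, step 16 and step 10.

Step 13 is the least certain. The dangers are oligomerisation at the aldehyde, translactonisation of the chromium alkoxide onto C12, and formation of the other C6 epimer; the C6 outcome is a prediction from the chair model and from analogy, not a known result. The fallback replaces the in-situ allylchromium by an isolable allylstannane that closes through an open transition state. It sets out from diol 17: Bu3SnCl and Zn in THF/aqueous NH4Cl convert the allylic bromide into the allylstannane diol F4; SO3·pyridine/DMSO/i-Pr2NEt oxidises the primary alcohol to the stannyl aldehyde F5; BF3·OEt2 (CH2Cl2, −78 °C, high dilution) closes the ring through an antiperiplanar open transition state, which favours the syn adduct, the 6R alcohol F6. F6 is acylated with retention by 26 (2,4,6-trichlorobenzoyl chloride, Et3N, then DMAP, toluene) and the route is rejoined at 28. If the chromium closure itself gives the 6R alcohol, that product is the same 6R alcohol F6 and is acylated in the same way.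

Step 16 may fail because the C6 carbinol is hindered and the activated oxygen can eliminate towards C7. The fallback inverts C6 by oxidation and reduction instead of SN2. It sets out from 21: Dess–Martin periodinane gives the C6 ketone F7; reagent-controlled reduction (2-methyl-CBS-oxazaborolidine with catecholborane, −78 °C, enantiomer chosen for the 6R product) gives the 6R alcohol F6; acylation with 26 under the same mixed-anhydride conditions rejoins the route at 28.

Step 10 may be slow because the acrylate alkene is 1,1-disubstituted and carries the bromide. The fallback forms the ring first and introduces C13 afterwards. It sets out from 13: acryloyl chloride and i-Pr2NEt give the acrylate ester F1; ring-closing metathesis of this monosubstituted acrylate (second-generation Grubbs catalyst RuCl2(H2IMes)(PCy3)(=CHPh), CH2Cl2, 40 °C) gives the unsubstituted butenolide F2; Morita–Baylis–Hillman hydroxymethylation (aqueous CH2O, PMe3, THF) gives the 3-(hydroxymethyl)butenolide F3; CBr4/PPh3 converts F3 into the bromide and the route is rejoined at 16.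

**Further compounds**

F1 | step 10 | (3R,5E)-5-(acetoxymethyl)-8-[(4S)-2,2,4-trimethyl-1,3-dioxan-4-yl]octa-1,5-dien-3-yl prop-2-enoate | CC(=O)OC/C(C[C@@H](OC(=O)C=C)C=C)=C/CC[C@]1(C)OC(C)(C)OCC1
F2 | step 10 | (2E)-2-{[(2R)-5-oxo-2,5-dihydrofuran-2-yl]methyl}-5-[(4S)-2,2,4-trimethyl-1,3-dioxan-4-yl]pent-2-en-1-yl acetate | CC(=O)OC/C(C[C@H]1OC(=O)C=C1)=C/CC[C@]2(C)OC(C)(C)OCC2
F3 | step 10 | (2E)-2-{[(2R)-4-(hydroxymethyl)-5-oxo-2,5-dihydrofuran-2-yl]methyl}-5-[(4S)-2,2,4-trimethyl-1,3-dioxan-4-yl]pent-2-en-1-yl acetate | CC(=O)OC/C(C[C@H]1OC(=O)C(CO)=C1)=C/CC[C@]2(C)OC(C)(C)OCC2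
F4 | step 13 | (2E,6S)-6,8-dihydroxy-6-methyl-2-({(2R)-5-oxo-4-[(tributylstannyl)methyl]-2,5-dihydrofuran-2-yl}methyl)oct-2-en-1-yl acetate | CC(=O)OC/C(C[C@H]1OC(=O)C(C[Sn](CCCC)(CCCC)CCCC)=C1)=C/CC[C@](C)(O)CCO
F5 | step 13 | (2E,6S)-6-hydroxy-6-methyl-8-oxo-2-({(2R)-5-oxo-4-[(tributylstannyl)methyl]-2,5-dihydrofuran-2-yl}methyl)oct-2-en-1-yl acetate | CC(=O)OC/C(C[C@H]1OC(=O)C(C[Sn](CCCC)(CCCC)CCCC)=C1)=C/CC[C@](C)(O)CC=O
F6 | step 13 | [(3aR,4R,6S,9E,11aR)-4,6-dihydroxy-6-methyl-3-methylidene-2-oxo-2,3,3a,4,5,6,7,8,11,11a-decahydrocyclodeca[b]furan-10-yl]methyl acetate (6R alcohol) | C=C1C(=O)O[C@@H]2C/C(COC(C)=O)=C\CC[C@](C)(O)C[C@@H](O)[C@@H]12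
F7 | step 16 | [(3aS,6S,9E,11aR)-6-hydroxy-6-methyl-3-methylidene-2,4-dioxo-2,3,3a,4,5,6,7,8,11,11a-decahydrocyclodeca[b]furan-10-yl]methyl acetate | C=C1C(=O)O[C@@H]2C/C(COC(C)=O)=C\CC[C@](C)(O)CC(=O)[C@@H]12
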